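## Retrosynthetic overview
1. The last bond made is the aryl C6–CH2 bond of the methylene bridge. The C6–CH3 group of the dearomatised triketone (ring B) is dehydrogenated at an anode to a methylidene triketone, and the free C6–H of the chromene (rings A and C) attacks it.
2. The quaternary C4 of ring B comes from a dearomative aromatic Claisen shift of the 4-O-linalyl ether of C2v-symmetric 3,5-dimethylphloroacetophenone. The carbinol stereocentre of natural (R)-linalool is traded for C4, and its ten carbons become the geranyl chain.
3. The tertiary aryl ether comes from a stereoretentive rhodium-catalysed O-allylation with (R)-linalyl methyl carbonate.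
4. The chromene half comes from Friedel–Crafts hexanoylation of phloroglucinol, then prenal condensation and oxa-6π closure.
5. Ring order: both carbocycles are bought as phloroglucinols. Pyran ring C is closed first (step 2), ring B is dearomatised in step 5, and no ring forms in the final coupling.

Assumption: ring B is drawn throughout in the enol tautomer of the target SMILES, CIP labels refer to the drawn tautomer, and natural (R)-(−)-linalool of at least 95% ee is used.

## Route

Step 1
Reactants: 1 benzene-1,3,5-triol (phloroglucinol); 2 hexanoyl chloride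
Product: 3 1-(2,4,6-trihydroxyphenyl)hexan-1-one
Conditions: AlCl3 (3.5 equiv), CH2Cl2–PhNO2, 0 to 40 °C; 1 M HCl work-up
Reagents that add atoms: none
Why: Friedel–Crafts acylation of a very electron-rich arene; the chelated ketone–AlCl3 complex is deactivated, so the reaction stops at the monoketone, and no stereocentre is formed.

Step 2
Reactants: 3 1-(2,4,6-trihydroxyphenyl)hexan-1-one; 4 3-methylbut-2-enal (prenal)
Product: 6 1-(5,7-dihydroxy-2,2-dimethyl-2H-chromen-8-yl)hexan-1-one, via prenylidene dienone 5 (not isolated)
Conditions: 4 (1.0 equiv), ethylenediammonium diacetate (10 mol %), PhMe–THF 4:1, 80 °C, Dean–Stark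
Reagents that add atoms: none
Why: Knoevenagel-type condensation at a free ring carbon gives dienone 5, whose oxa-6π electrocyclisation through the carbonyl oxygen next to the acyl group closes ring C to the 8-acyl chromene (7-OH stays chelated to the ketone); the 6-acyl regioisomer is removed by chromatography.

Step 3
Reactants: 7 1-(2,4,6-trihydroxyphenyl)ethan-1-one (phloroacetophenone)
Product: 9 1-(2,4,6-trihydroxy-3,5-dimethylphenyl)ethan-1-one, via monomethyl ketone 8 (not isolated)
Conditions: MeI (2.1 equiv), NaOMe (2.2 equiv), MeOH, 0 to 40 °C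
Reagents that add atoms: iodomethane, CI
Why: Phenolate C-alkylation (SN2 on MeI) in a protic solvent, which favours carbon over oxygen attack; two equivalents carry 7 through 8 to the symmetric aromatic compound 9, and under- and over-methylated material is removed by crystallisation.

Step 4
Reactants: 10 (3R)-3,7-dimethylocta-1,6-dien-3-ol, (R)-(−)-linalool
Product: 12 methyl (3R)-3,7-dimethylocta-1,6-dien-3-yl carbonate, via lithium linaloolate 11 (not isolated)
Conditions: n-BuLi (1.05 equiv), THF, −78 °C; ClCO2Me (1.2 equiv), −78 °C to rt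
Reagents that add atoms: methyl chloroformate, COC(=O)Cl
Why: O-acylation of a tertiary lithium alkoxide with a chloroformate; the C–O bond at the stereocentre is not touched, so the (R) configuration bought with 10 is kept.

Step 5
Reactants: 9 1-(2,4,6-trihydroxy-3,5-dimethylphenyl)ethan-1-one; 12 methyl (3R)-3,7-dimethylocta-1,6-dien-3-yl carbonate
Product: 15 (4R)-2-acetyl-4-[(2E)-3,7-dimethylocta-2,6-dien-1-yl]-3,5-dihydroxy-4,6-dimethylcyclohexa-2,5-dien-1-one, via sodium phenoxide 13 (not isolated), via aryl linalyl ether 14 (not isolated)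
Conditions: 9, NaN(SiMe3)2 (1.0 equiv), THF, 0 °C; 12, [Rh(cod)Cl]2 (5 mol %), P(OPh)3 (20 mol %), −10 °C to rt; then 1,2-bis(diphenylphosphino)ethane (25 mol %), PhMe, 80 °C; 1 M HCl work-up; AgNO3–SiO2 chromatography (removes the Z isomer)
Reagents that add atoms: none
Why: Proposed new method: the phosphite-modified monovalent rhodium catalyst ionises the tertiary carbonate with inversion to a configurationally stable enyl (σ+π) complex, and the most acidic, non-chelated 4-phenoxide 13 attacks its tertiary carbon with a second inversion (net retention) faster than the enyl can isomerise, giving (R)-ether 14; once the diphosphine has tied up the rhodium, 14 undergoes a suprafacial chair-like aromatic Claisen shift onto either of the two equivalent methyl-bearing ortho carbons, so no regioisomer and no rearomatisation are possible, and with the homoprenyl chain outside (away from the second ortho methyl) the (R) carbinol centre gives the E alkene and (4R), which enolisation to the triketone locks in; the closest known reactions are the stereospecific rhodium-catalysed allylic etherification of secondary carbonates with ortho-substituted phenoxides, the stereospecific substitution of tertiary allylic carbonates by carbon nucleophiles, and aromatic Claisen rearrangement with 1,3-chirality transfer.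

Step 6
Reactants: 15 (4R)-2-acetyl-4-[(2E)-3,7-dimethylocta-2,6-dien-1-yl]-3,5-dihydroxy-4,6-dimethylcyclohexa-2,5-dien-1-one; 6 1-(5,7-dihydroxy-2,2-dimethyl-2H-chromen-8-yl)hexan-1-one
Product: 17 (4R)-2-acetyl-4-[(2E)-3,7-dimethylocta-2,6-dien-1-yl]-6-[(8-hexanoyl-5,7-dihydroxy-2,2-dimethyl-2H-chromen-6-yl)methyl]-3,5-dihydroxy-4-methylcyclohexa-2,5-dien-1-one (target), via methylidene triketone 16 (not isolated)
Conditions: undivided cell, graphite anode, Pt cathode, TEMPO (20 mol %), 2,6-lutidine (1.2 equiv), n-Bu4NBF4 (0.1 M), MeCN–HFIP 4:1, 6 (1.3 equiv), 5 mA cm−2, 2.2 F mol−1, 25–35 °C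
Reagents that add atoms: none
Why: Proposed new method: lutidine ionises only the strongly acidic triketone 15 (pKa about 5) and not the chelated phenol 6 (pKa about 8), so the oxoammonium ion made at the anode (about +0.7 V vs SCE, far below the alkenes and the neutral phenol) takes two electrons and two protons from the enolate and its C6–CH3 group to give methylidene triketone 16, a very strong Michael acceptor; the only free ring carbon of 6 (C6, between two OH groups) attacks it, rearomatisation gives the bridge C–C bond, the protons leave as H2 at the cathode, and the quaternary C4 is not touched; the closest known reactions are the chemical oxidation of C-methyl dearomatised acylphloroglucinols with TEMPO/Ag2O or PhI(OAc)2 to the same kind of quinone methide (so far trapped by alkenes in hetero-Diels–Alder reactions) and the Michael addition of acylphloroglucinols to alkylidene triketones.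

## Compound list
1 | benzene-1,3,5-triol (phloroglucinol) | Oc1cc(O)cc(O)c1 | starting material
2 | hexanoyl chloride | CCCCCC(=O)Cl | starting material
3 | 1-(2,4,6-trihydroxyphenyl)hexan-1-one | CCCCCC(=O)c1c(O)cc(O)cc1O | intermediate
4 | 3-methylbut-2-enal (prenal) | CC(C)=CC=O | starting material
5 | 2-hexanoyl-3,5-dihydroxy-6-(3-methylbut-2-en-1-ylidene)cyclohexa-2,4-dien-1-one (not isolated) | CCCCCC(=O)C1=C(O)C=C(O)C(=CC=C(C)C)C1=O | intermediate
6 | 1-(5,7-dihydroxy-2,2-dimethyl-2H-chromen-8-yl)hexan-1-one | CCCCCC(=O)c1c(O)cc(O)c2c1OC(C)(C)C=C2 | intermediate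
7 | 1-(2,4,6-trihydroxyphenyl)ethan-1-one | CC(=O)c1c(O)cc(O)cc1O | starting material
8 | 1-(2,4,6-trihydroxy-3-methylphenyl)ethan-1-one (not isolated) | CC(=O)c1c(O)cc(O)c(C)c1O | intermediate
9 | 1-(2,4,6-trihydroxy-3,5-dimethylphenyl)ethan-1-one | CC(=O)c1c(O)c(C)c(O)c(C)c1O | intermediate
10 | (3R)-3,7-dimethylocta-1,6-dien-3-ol, (R)-(−)-linalool | C=C[C@](C)(O)CCC=C(C)C | starting material
11 | lithium (3R)-3,7-dimethylocta-1,6-dien-3-olate (not isolated) | C=C[C@](C)([O-])CCC=C(C)C.[Li+] | intermediate
12 | methyl (3R)-3,7-dimethylocta-1,6-dien-3-yl carbonate | C=C[C@](C)(OC(=O)OC)CCC=C(C)C | intermediate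
13 | sodium 4-acetyl-3,5-dihydroxy-2,6-dimethylphenolate (not isolated) | CC(=O)c1c(O)c(C)c([O-])c(C)c1O.[Na+] | intermediate
14 | 1-(4-{[(3R)-3,7-dimethylocta-1,6-dien-3-yl]oxy}-2,6-dihydroxy-3,5-dimethylphenyl)ethan-1-one (not isolated) | CC(=O)c1c(O)c(C)c(O[C@@](C)(C=C)CCC=C(C)C)c(C)c1O | intermediate
15 | (4R)-2-acetyl-4-[(2E)-3,7-dimethylocta-2,6-dien-1-yl]-3,5-dihydroxy-4,6-dimethylcyclohexa-2,5-dien-1-one | CC1=C(O)[C@@](C)(C/C=C(\C)CCC=C(C)C)C(O)=C(C(C)=O)C1=O | intermediate
16 | 2-acetyl-4-[(2E)-3,7-dimethylocta-2,6-dien-1-yl]-3-hydroxy-4-methyl-6-methylidenecyclohex-2-ene-1,5-dione; C4 arranged in space as in 15 (label 4S here because the ranking of the two ring branches changes); not isolated | C=C1C(=O)[C@@](C)(C/C=C(\C)CCC=C(C)C)C(O)=C(C(C)=O)C1=O | intermediate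
17 | (4R)-2-acetyl-4-[(2E)-3,7-dimethylocta-2,6-dien-1-yl]-6-[(8-hexanoyl-5,7-dihydroxy-2,2-dimethyl-2H-chromen-6-yl)methyl]-3,5-dihydroxy-4-methylcyclohexa-2,5-dien-1-one | CCCCCC(=O)c1c(O)c(CC2=C(O)[C@@](C)(C/C=C(\C)CCC=C(C)C)C(O)=C(C(C)=O)C2=O)c(O)c2c1OC(C)(C)C=C2 | target

## Step count
Total step count: 6.
Longest linear sequence: 3 steps (7 → 9 → 15 → 17). The branches 10 → 12 → 15 → 17 and 1 → 3 → 6 → 17 are equally long.

## Three steps most likely to fail

**Step 5 (new).**
- The hindered phenoxide may attack the primary allyl terminus and give the O-geranyl ether.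
- It may instead react through carbon, which gives no stereocontrol.
- Ether 14 may lose ee through enyl isomerisation or ionisation.
- About one quarter to one third of the Claisen product is expected as the Z isomer, which carries the opposite C4 configuration and must be removed.
- Leakage through a boat transition state would lower the ee of 15, so the ee is checked by chiral HPLC.

The fallback uses known chemistry and sets out from 9. C-selective dearomative alkylation with geranyl bromide in aqueous KOH–MeOH at 0 °C gives racemic 2-acetyl-4-[(2E)-3,7-dimethylocta-2,6-dien-1-yl]-3,5-dihydroxy-4,6-dimethylcyclohexa-2,5-dien-1-one F1 as the pure E isomer. The enantiomers are separated by preparative HPLC on a cellulose tris(3,5-dimethylphenylcarbamate) phase. The (4R) enantiomer is 15, where the fallback rejoins the route. The (4S)-enantiomer of 15 F2 is set aside. The assignment is made by ECD.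

**Step 6 (new).**
- The oxoammonium ion may also oxidise 6 or the product 17.
- Triketone 16 may oligomerise before it is trapped.

The fallback uses known chemistry and sets out from 15. It replaces electron transfer by polar selenium chemistry. PhSeCl–pyridine in CH2Cl2 at 0 °C selenenylates the enol at C6 to give 2-acetyl-4-[(2E)-3,7-dimethylocta-2,6-dien-1-yl]-3-hydroxy-4,6-dimethyl-6-(phenylselanyl)cyclohex-2-ene-1,5-dione F3 (both C6 epimers, C4 as in 15). mCPBA at −78 °C gives the corresponding selenoxide F4. On warming in the presence of 6 and i-Pr2NH, F4 undergoes syn elimination towards the only β-hydrogens, those of the methyl group. The fallback rejoins the route at 16, which 6 traps to give 17.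

**Step 2.**
- The oxa-6π closure can also use the oxygen para to the acyl group and give the 6-acyl chromene.
- A second chromene ring can form.

The fallback sets out from 3. The non-chelated 4-OH is silylated selectively (i-Pr3SiCl, imidazole, DMF, 0 °C) to give 1-{2,6-dihydroxy-4-[(triisopropylsilyl)oxy]phenyl}hexan-1-one F5. Condensation with 4 under the step 2 conditions can now close only through the oxygen next to the ketone, giving 1-{7-hydroxy-2,2-dimethyl-5-[(triisopropylsilyl)oxy]-2H-chromen-8-yl}hexan-1-one F6. n-Bu4NF–AcOH in THF removes the silyl group, and the fallback rejoins the route at 6.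

## Further compounds
F1 | step 5 | racemic 2-acetyl-4-[(2E)-3,7-dimethylocta-2,6-dien-1-yl]-3,5-dihydroxy-4,6-dimethylcyclohexa-2,5-dien-1-one | CC1=C(O)C(C)(C/C=C(\C)CCC=C(C)C)C(O)=C(C(C)=O)C1=O
F2 | step 5 | (4S)-2-acetyl-4-[(2E)-3,7-dimethylocta-2,6-dien-1-yl]-3,5-dihydroxy-4,6-dimethylcyclohexa-2,5-dien-1-one | CC1=C(O)[C@](C)(C/C=C(\C)CCC=C(C)C)C(O)=C(C(C)=O)C1=O
F3 | step 6 | 2-acetyl-4-[(2E)-3,7-dimethylocta-2,6-dien-1-yl]-3-hydroxy-4,6-dimethyl-6-(phenylselanyl)cyclohex-2-ene-1,5-dione (C4 as in 15, both C6 epimers) | CC1([Se]c2ccccc2)C(=O)[C@@](C)(C/C=C(\C)CCC=C(C)C)C(O)=C(C(C)=O)C1=O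
F4 | step 6 | 2-acetyl-4-[(2E)-3,7-dimethylocta-2,6-dien-1-yl]-3-hydroxy-4,6-dimethyl-6-(phenylseleninyl)cyclohex-2-ene-1,5-dione (C4 as in 15) | CC1([Se](=O)c2ccccc2)C(=O)[C@@](C)(C/C=C(\C)CCC=C(C)C)C(O)=C(C(C)=O)C1=O
F5 | step 2 | 1-{2,6-dihydroxy-4-[(triisopropylsilyl)oxy]phenyl}hexan-1-one | CCCCCC(=O)c1c(O)cc(O[Si](C(C)C)(C(C)C)C(C)C)cc1O
F6 | step 2 | 1-{7-hydroxy-2,2-dimethyl-5-[(triisopropylsilyl)oxy]-2H-chromen-8-yl}hexan-1-one | CCCCCC(=O)c1c(O)cc(O[Si](C(C)C)(C(C)C)C(C)C)c2c1OC(C)(C)C=C2
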